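**Retrosynthetic overview**

1. The C12 acetate comes from acylation after acidolysis of a chiral 1-arylethyl ether. The (Z)-C14=C15 alkene comes from a Wittig reaction on a C14 aldehyde. The (E)-C5=C6 alkene comes from cross-metathesis of a C8 allyl group with methyl (4S)-4-acetoxyhex-5-enoate.
2. The cyclopentenone (C8–C9–C10–C11–C12) comes from a 2,2-dichloro-3-alkoxycyclopentanone: radical allylation then radical reduction at C8, and Saegusa–Ito oxidation for C10=C11.
3. Key disconnection: the five-membered ring comes from a four-membered ring (C8, C9, C11, C12) plus C10 from diazomethane. The cyclobutanone comes from dichloroketene (C8=C9) and a chiral 2-alkoxy-1-alkene (C11=C12). Three components are joined in one operation.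
4. Enabling feature: the C12 oxygen sits β to the C9 carbonyl (O–C12–C8–C9=O), which is the polarity pattern of a ketene/enol-ether cycloadduct. C10 is an unsubstituted carbon between C9 and C11 and can be inserted last. Chlorine on C8 blocks migration of C8 and keeps the two arms of C12 different.
5. Ring order: the molecule has one ring. It is closed four-membered and expanded to five-membered within step 4.

Key step: step 4

Remark: prostanoid numbering is used for ring atoms of the target (C1 ester carbon, C9 ring ketone, C8 and C12 ring stereocenters, C20 chain methyl).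

Assumption: the (S)-carbinol auxiliary is taken to direct the ketene to the alkene face that gives the C12 configuration of the target (model in step 4). If the sense were the opposite, the (R)-alcohol would be used in its place with no other change.

**Route**

Step 1
Reactants: 1 methyl 3,3-dimethoxypropanoate
Product: 2 3,3-dimethoxypropanoic acid
Conditions: LiOH, THF/H2O, 0 °C to rt; then 1 M HCl to pH 4, 0 °C
Reagents that add atoms: lithium hydroxide, [Li+].[OH-]
Why: Ester saponification; brief cold acidification to pH 4 should leave the dimethyl acetal intact.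

Step 2
Reactants: 2 3,3-dimethoxypropanoic acid; 3 (1S)-1-[2,4,6-tri(propan-2-yl)phenyl]ethan-1-ol
Product: 4 (1S)-1-[2,4,6-tri(propan-2-yl)phenyl]ethyl 3,3-dimethoxypropanoate
Conditions: DCC, DMAP (cat.), CH2Cl2, 0 °C to rt
Reagents that add atoms: none
Why: Steglich esterification acylates the hindered secondary alcohol on oxygen, so the (S) carbinol center is not touched.

Step 3
Reactants: 4 (1S)-1-[2,4,6-tri(propan-2-yl)phenyl]ethyl 3,3-dimethoxypropanoate
Product: 5 2-{(1S)-1-[(4,4-dimethoxybut-1-en-2-yl)oxy]ethyl}-1,3,5-tri(propan-2-yl)benzene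
Conditions: dimethyltitanocene (C5H5)2Ti(CH3)2, toluene, 65 °C, dark; filtration through basic alumina
Reagents that add atoms: dimethyltitanocene, C[Ti](C)(C1C=CC=C1)C1C=CC=C1
Why: Petasis methylenation (titanium methylidene) converts the ester carbonyl into the 1,1-disubstituted enol ether under non-acidic conditions that spare the acetal.

Step 4
Reactants: 5 2-{(1S)-1-[(4,4-dimethoxybut-1-en-2-yl)oxy]ethyl}-1,3,5-tri(propan-2-yl)benzene; 6 dichloroacetyl chloride; 7 diazomethane
Product: 10 (3S)-2,2-dichloro-3-(2,2-dimethoxyethyl)-3-{(1S)-1-[2,4,6-tri(propan-2-yl)phenyl]ethoxy}cyclopentan-1-one, via dichloroketene 8 (not isolated), via dichlorocyclobutanone 9 (not isolated)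
Conditions: 6, Et3N (slow addition), hexane, 0 °C to rt; filtration under argon; then 7 in Et2O, MeOH (cat.), 0 °C
Reagents that add atoms: none
Why: Triethylamine dehydrochlorinates 6 to dichloroketene 8, which undergoes a thermal [2+2] cycloaddition (antarafacial on the ketene, in the limit stepwise through an oxocarbenium/enolate zwitterion) with the electron-rich alkene of 5, the nucleophilic CH2 terminus bonding to the ketene carbonyl carbon and the oxygen-bearing carbon to CCl2, so that 9 carries the ether β to the ketone; diazomethane then adds to the activated carbonyl of 9 and the betaine loses N2 with 1,2-shift of the CH2 carbon (Tiffeneau–Demjanov-type one-carbon ring expansion). The closest known reaction type is the haloketene–enol ether cycloaddition followed by diazomethane homologation of the α,α-dichlorocyclobutanone, used as a three-carbon cyclopentanone annulation. The four-membered ring is closed by cycloaddition (two C–C bonds at once) and the five-membered ring arises from it by insertion of one carbon between the carbonyl carbon and the CH2 group. The new quaternary stereocenter is controlled by the (S)-carbinol auxiliary on the enol ether oxygen: in the s-cis conformer with the carbinol C–H in the alkene plane the triisopropylphenyl group should block one face and the ketene add to the other, and the ring expansion does not touch this center. The step needs face selectivity in the cycloaddition and regioselective migration in the expansion; the first rests on the auxiliary (the diastereomers remain separable), the second on the two chlorine atoms, which make the CCl2 carbon a poor migrating group and also keep the two arms of the quaternary carbon different so that its configuration is not lost.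

Step 5
Reactants: 10 (3S)-2,2-dichloro-3-(2,2-dimethoxyethyl)-3-{(1S)-1-[2,4,6-tri(propan-2-yl)phenyl]ethoxy}cyclopentan-1-one; 11 tributyl(prop-2-en-1-yl)stannane
Product: 12 (2R,3S)-2-chloro-3-(2,2-dimethoxyethyl)-2-(prop-2-en-1-yl)-3-{(1S)-1-[2,4,6-tri(propan-2-yl)phenyl]ethoxy}cyclopentan-1-one (allyl trans to the ether oxygen)
Conditions: allylSnBu3 (1.2 equiv), AIBN (cat.), benzene, 80 °C
Reagents that add atoms: none
Why: Keck radical allylation: the tin radical abstracts one chlorine of the activated gem-dichloride and the α-keto radical adds to the allylstannane on the face opposite the bulky aryl-ethoxy group, the gem-dichloride being expected to react faster than the tertiary monochloride product.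

Step 6
Reactants: 12 (2R,3S)-2-chloro-3-(2,2-dimethoxyethyl)-2-(prop-2-en-1-yl)-3-{(1S)-1-[2,4,6-tri(propan-2-yl)phenyl]ethoxy}cyclopentan-1-one
Product: 13 (2R,3S)-3-(2,2-dimethoxyethyl)-2-(prop-2-en-1-yl)-3-{(1S)-1-[2,4,6-tri(propan-2-yl)phenyl]ethoxy}cyclopentan-1-one (allyl cis to the ether oxygen)
Conditions: Bu3SnH, AIBN (cat.), benzene, 80 °C
Reagents that add atoms: none
Why: Radical dechlorination with Bu3SnH: the planar α-keto radical should take hydrogen from the face opposite the aryl-ethoxy group, which places the allyl group cis to the ether oxygen (the C8 configuration of the target), and no enolate is formed so the β-alkoxy group cannot be eliminated.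

Step 7
Reactants: 13 (2R,3S)-3-(2,2-dimethoxyethyl)-2-(prop-2-en-1-yl)-3-{(1S)-1-[2,4,6-tri(propan-2-yl)phenyl]ethoxy}cyclopentan-1-one
Product: 16 (4R,5R)-4-(2,2-dimethoxyethyl)-5-(prop-2-en-1-yl)-4-{(1S)-1-[2,4,6-tri(propan-2-yl)phenyl]ethoxy}cyclopent-2-en-1-one, via lithium enolate 14 (not isolated), via silyl enol ether 15 (not isolated)
Conditions: LiN(iPr)2, Me3SiCl, THF, −78 °C; then Pd(OAc)2, MeCN, rt
Reagents that add atoms: none
Why: Kinetic deprotonation at the unhindered ring CH2 next to the carbonyl with internal silyl quench, then Saegusa–Ito oxidation (palladium enolate, β-hydride elimination) gives the enone; the C–H next to the quaternary carbon is not removed, so neither β-elimination nor epimerisation is expected.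

Step 8
Reactants: 17 methyl 4-oxobutanoate; 18 ethenylmagnesium bromide
Product: 19 methyl 4-hydroxyhex-5-enoate (racemic)
Conditions: THF, −78 °C; aq. NH4Cl
Reagents that add atoms: none
Why: Grignard addition to the aldehyde, which is far more electrophilic than the ester at −78 °C; the new carbinol is racemic at this stage.

Step 9
Reactants: 19 methyl 4-hydroxyhex-5-enoate (racemic)
Product: 20 methyl (4S)-4-acetoxyhex-5-enoate
Conditions: Candida antarctica lipase B (immobilised), vinyl acetate, hexane, 30 °C, to about half conversion; chromatography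
Reagents that add atoms: vinyl acetate, CC(=O)OC=C
Why: Lipase-catalysed kinetic resolution by transesterification: with vinyl as the smaller and the ester chain as the larger substituent the enzyme should acylate the (S)-alcohol (the usual empirical preference for secondary alcohols), and the unreacted (R)-alcohol is removed.

Step 10
Reactants: 16 (4R,5R)-4-(2,2-dimethoxyethyl)-5-(prop-2-en-1-yl)-4-{(1S)-1-[2,4,6-tri(propan-2-yl)phenyl]ethoxy}cyclopent-2-en-1-one; 20 methyl (4S)-4-acetoxyhex-5-enoate
Product: 21 methyl (4S,5E)-4-acetoxy-7-[(1R,5R)-5-(2,2-dimethoxyethyl)-2-oxo-5-{(1S)-1-[2,4,6-tri(propan-2-yl)phenyl]ethoxy}cyclopent-3-en-1-yl]hept-5-enoate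
Conditions: 20 (3 equiv), second-generation Grubbs catalyst (5 mol%), CH2Cl2, 40 °C
Reagents that add atoms: none
Why: Olefin cross-metathesis between the unhindered allyl group and the secondary allylic acetate used in excess; the E alkene is the thermodynamically favoured product, and the cyclic enone and the acetate-bearing stereocenter are not affected.

Step 11
Reactants: 21 methyl (4S,5E)-4-acetoxy-7-[(1R,5R)-5-(2,2-dimethoxyethyl)-2-oxo-5-{(1S)-1-[2,4,6-tri(propan-2-yl)phenyl]ethoxy}cyclopent-3-en-1-yl]hept-5-enoate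
Product: 22 methyl (4S,5E)-4-acetoxy-7-[(1R,5R)-2-oxo-5-(2-oxoethyl)-5-{(1S)-1-[2,4,6-tri(propan-2-yl)phenyl]ethoxy}cyclopent-3-en-1-yl]hept-5-enoate
Conditions: LiBF4, MeCN/H2O (98:2), rt to 40 °C
Reagents that add atoms: water, O
Why: Mild Lewis-acid hydrolysis of the dimethyl acetal (oxocarbenium ion, water), under which the hindered benzylic ether, the allylic acetate and the methyl ester should survive.

Step 12
Reactants: 22 methyl (4S,5E)-4-acetoxy-7-[(1R,5R)-2-oxo-5-(2-oxoethyl)-5-{(1S)-1-[2,4,6-tri(propan-2-yl)phenyl]ethoxy}cyclopent-3-en-1-yl]hept-5-enoate; 23 hexyl(triphenyl)phosphonium bromide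
Product: 25 methyl (4S,5E)-4-acetoxy-7-[(1R,5R)-5-[(2Z)-oct-2-en-1-yl]-2-oxo-5-{(1S)-1-[2,4,6-tri(propan-2-yl)phenyl]ethoxy}cyclopent-3-en-1-yl]hept-5-enoate, via phosphorus ylide 24 (not isolated)
Conditions: 23, NaN(SiMe3)2, THF, 0 °C; then 22, −78 °C to 0 °C
Reagents that add atoms: none
Why: Wittig olefination with a non-stabilised ylide under salt-free conditions gives the Z alkene under kinetic control, the aldehyde reacting much faster than the enone or the esters at −78 °C.

Step 13
Reactants: 25 methyl (4S,5E)-4-acetoxy-7-[(1R,5R)-5-[(2Z)-oct-2-en-1-yl]-2-oxo-5-{(1S)-1-[2,4,6-tri(propan-2-yl)phenyl]ethoxy}cyclopent-3-en-1-yl]hept-5-enoate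
Product: 26 methyl (4S,5E)-4-acetoxy-7-[(1R,5R)-5-hydroxy-5-[(2Z)-oct-2-en-1-yl]-2-oxocyclopent-3-en-1-yl]hept-5-enoate
Conditions: CF3CO2H, CH2Cl2, 0 °C; aq. NaHCO3
Reagents that add atoms: none
Why: Acidolysis of the 1-arylethyl ether by an SN1 path through the benzylic cation cleaves the O–CH(CH3)Ar bond and not the bond to the ring, so the quaternary carbinol keeps its configuration.

Step 14
Reactants: 26 methyl (4S,5E)-4-acetoxy-7-[(1R,5R)-5-hydroxy-5-[(2Z)-oct-2-en-1-yl]-2-oxocyclopent-3-en-1-yl]hept-5-enoate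
Product: 27 methyl (4S,5E)-4-acetoxy-7-[(1R,5R)-5-acetoxy-5-[(2Z)-oct-2-en-1-yl]-2-oxocyclopent-3-en-1-yl]hept-5-enoate (target)
Conditions: Ac2O, DMAP, Et3N, CH2Cl2, rt
Reagents that add atoms: acetic anhydride, CC(=O)OC(C)=O
Why: DMAP-catalysed acyl transfer to the tertiary alcohol touches no stereocenter; β-elimination of the new acetate would need a cyclopentadienone and is not expected, and the C8 configuration set in step 6 (side chains trans) is expected to be the more stable one under the mildly basic conditions.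

**Compound list**

1 | methyl 3,3-dimethoxypropanoate | COC(=O)CC(OC)OC | starting material
2 | 3,3-dimethoxypropanoic acid | OC(=O)CC(OC)OC | intermediate
3 | (1S)-1-[2,4,6-tri(propan-2-yl)phenyl]ethan-1-ol | C[C@H](O)c1c(C(C)C)cc(C(C)C)cc1C(C)C | starting material
4 | (1S)-1-[2,4,6-tri(propan-2-yl)phenyl]ethyl 3,3-dimethoxypropanoate | COC(OC)CC(=O)O[C@@H](C)c1c(C(C)C)cc(C(C)C)cc1C(C)C | intermediate
5 | 2-{(1S)-1-[(4,4-dimethoxybut-1-en-2-yl)oxy]ethyl}-1,3,5-tri(propan-2-yl)benzene | COC(OC)CC(=C)O[C@@H](C)c1c(C(C)C)cc(C(C)C)cc1C(C)C | intermediate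
6 | dichloroacetyl chloride | ClC(Cl)C(Cl)=O | starting material
7 | diazomethane (ethereal solution, freshly generated from commercial N-methyl-N-nitroso-4-toluenesulfonamide) | C=[N+]=[N-] | starting material
8 | dichloroketene | ClC(Cl)=C=O | intermediate (not isolated)
9 | (3R)-2,2-dichloro-3-(2,2-dimethoxyethyl)-3-{(1S)-1-[2,4,6-tri(propan-2-yl)phenyl]ethoxy}cyclobutan-1-one | COC(OC)C[C@@]1(O[C@@H](C)c2c(C(C)C)cc(C(C)C)cc2C(C)C)CC(=O)C1(Cl)Cl | intermediate (not isolated)
10 | (3S)-2,2-dichloro-3-(2,2-dimethoxyethyl)-3-{(1S)-1-[2,4,6-tri(propan-2-yl)phenyl]ethoxy}cyclopentan-1-one | COC(OC)C[C@@]1(O[C@@H](C)c2c(C(C)C)cc(C(C)C)cc2C(C)C)CCC(=O)C1(Cl)Cl | intermediate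
11 | tributyl(prop-2-en-1-yl)stannane | C=CC[Sn](CCCC)(CCCC)CCCC | starting material
12 | (2R,3S)-2-chloro-3-(2,2-dimethoxyethyl)-2-(prop-2-en-1-yl)-3-{(1S)-1-[2,4,6-tri(propan-2-yl)phenyl]ethoxy}cyclopentan-1-one | COC(OC)C[C@@]1(O[C@@H](C)c2c(C(C)C)cc(C(C)C)cc2C(C)C)CCC(=O)[C@]1(CC=C)Cl | intermediate
13 | (2R,3S)-3-(2,2-dimethoxyethyl)-2-(prop-2-en-1-yl)-3-{(1S)-1-[2,4,6-tri(propan-2-yl)phenyl]ethoxy}cyclopentan-1-one | COC(OC)C[C@@]1(O[C@@H](C)c2c(C(C)C)cc(C(C)C)cc2C(C)C)CCC(=O)[C@@H]1CC=C | intermediate
14 | lithium enolate of 13 (enolate double bond between the carbonyl carbon and the ring CH2; stereocenters as in 13) | COC(OC)C[C@@]1(O[C@@H](C)c2c(C(C)C)cc(C(C)C)cc2C(C)C)CC=C(O[Li])[C@@H]1CC=C | intermediate (not isolated)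
15 | trimethylsilyl enol ether of 13 (1-trimethylsilyloxycyclopent-1-ene; stereocenters as in 13) | COC(OC)C[C@@]1(O[C@@H](C)c2c(C(C)C)cc(C(C)C)cc2C(C)C)CC=C(O[Si](C)(C)C)[C@@H]1CC=C | intermediate (not isolated)
16 | (4R,5R)-4-(2,2-dimethoxyethyl)-5-(prop-2-en-1-yl)-4-{(1S)-1-[2,4,6-tri(propan-2-yl)phenyl]ethoxy}cyclopent-2-en-1-one | COC(OC)C[C@@]1(O[C@@H](C)c2c(C(C)C)cc(C(C)C)cc2C(C)C)C=CC(=O)[C@@H]1CC=C | intermediate
17 | methyl 4-oxobutanoate | COC(=O)CCC=O | starting material
18 | ethenylmagnesium bromide | C=C[Mg]Br | starting material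
19 | methyl 4-hydroxyhex-5-enoate (racemic) | COC(=O)CCC(O)C=C | intermediate
20 | methyl (4S)-4-acetoxyhex-5-enoate | C=C[C@H](CCC(=O)OC)OC(C)=O | intermediate
21 | methyl (4S,5E)-4-acetoxy-7-[(1R,5R)-5-(2,2-dimethoxyethyl)-2-oxo-5-{(1S)-1-[2,4,6-tri(propan-2-yl)phenyl]ethoxy}cyclopent-3-en-1-yl]hept-5-enoate | COC(OC)C[C@@]1(O[C@@H](C)c2c(C(C)C)cc(C(C)C)cc2C(C)C)C=CC(=O)[C@@H]1C/C=C/[C@H](CCC(=O)OC)OC(C)=O | intermediate
22 | methyl (4S,5E)-4-acetoxy-7-[(1R,5R)-2-oxo-5-(2-oxoethyl)-5-{(1S)-1-[2,4,6-tri(propan-2-yl)phenyl]ethoxy}cyclopent-3-en-1-yl]hept-5-enoate | O=CC[C@@]1(O[C@@H](C)c2c(C(C)C)cc(C(C)C)cc2C(C)C)C=CC(=O)[C@@H]1C/C=C/[C@H](CCC(=O)OC)OC(C)=O | intermediate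
23 | hexyl(triphenyl)phosphonium bromide | CCCCCC[P+](c1ccccc1)(c1ccccc1)c1ccccc1.[Br-] | starting material
24 | hexylidene(triphenyl)phosphorane | CCCCCC=P(c1ccccc1)(c1ccccc1)c1ccccc1 | intermediate (not isolated)
25 | methyl (4S,5E)-4-acetoxy-7-[(1R,5R)-5-[(2Z)-oct-2-en-1-yl]-2-oxo-5-{(1S)-1-[2,4,6-tri(propan-2-yl)phenyl]ethoxy}cyclopent-3-en-1-yl]hept-5-enoate | CCCCC/C=C\C[C@@]1(O[C@@H](C)c2c(C(C)C)cc(C(C)C)cc2C(C)C)C=CC(=O)[C@@H]1C/C=C/[C@H](CCC(=O)OC)OC(C)=O | intermediate
26 | methyl (4S,5E)-4-acetoxy-7-[(1R,5R)-5-hydroxy-5-[(2Z)-oct-2-en-1-yl]-2-oxocyclopent-3-en-1-yl]hept-5-enoate | CCCCC/C=C\C[C@@]1(O)C=CC(=O)[C@@H]1C/C=C/[C@H](CCC(=O)OC)OC(C)=O | intermediate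
27 | methyl (4S,5E)-4-acetoxy-7-[(1R,5R)-5-acetoxy-5-[(2Z)-oct-2-en-1-yl]-2-oxocyclopent-3-en-1-yl]hept-5-enoate | CCCCC/C=C\C[C@@]1(OC(C)=O)C=CC(=O)[C@@H]1C/C=C/[C@H](CCC(=O)OC)OC(C)=O | target

**Totals**

Total step count: 14. Longest linear sequence: 12 steps (steps 1 to 7 and 10 to 14).

**Steps most likely to fail**

Step 4. Face discrimination by the auxiliary may be weaker on a 1,1-disubstituted enol ether than on the 1,2-disubstituted enol ethers for which this control element is established. The acid-labile enol ether may also be consumed by the ammonium salt before the ketene is trapped in the telescoped procedure. The fallback sets out from 5 and comes back at 10. Dichloroketene would be generated reductively from trichloroacetyl chloride with zinc–copper couple (POCl3, Et2O), so no ammonium salt is present, and the cyclobutanone would be isolated. Compound 9 and its epimer at the quaternary carbon, (3S)-2,2-dichloro-3-(2,2-dimethoxyethyl)-3-{(1S)-1-[2,4,6-tri(propan-2-yl)phenyl]ethoxy}cyclobutan-1-one F1, are diastereomers because of the auxiliary and would be separated by chromatography or crystallisation. Pure 9 would then be ring-expanded with diazomethane in a separate operation to 10. Stereocontrol then rests on resolution through the auxiliary and not on induction.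

Step 5. The monochloride product may be allylated a second time, or the radical chain may not carry with the gem-dichloride. The fallback sets out from 5 and comes back at 13; it brings the allyl group in with the ketene. Pent-4-enoic acid would be chlorinated as its dianion (LiN(iPr)2, then CCl4) to 2-chloropent-4-enoic acid F2 and converted with oxalyl chloride into 2-chloropent-4-enoyl chloride F3. With Et3N in the presence of 5 this gives allyl(chloro)ketene F4 and the cycloadduct (3R)-2-chloro-3-(2,2-dimethoxyethyl)-2-(prop-2-en-1-yl)-3-{(1S)-1-[2,4,6-tri(propan-2-yl)phenyl]ethoxy}cyclobutan-1-one F5 (mixture of epimers at the chlorinated carbon). Diazomethane would expand F5, again with migration of the unchlorinated CH2, to 12 together with its (2S,3S) epimer F6. Both would be reduced with Bu3SnH under the conditions of step 6 to the same ketone 13.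

Step 12. The basic ylide may enolise the β-alkoxy aldehyde (with loss of the ether by elimination), attack the enone, or give an eroded Z/E ratio. The fallback sets out from 22 and comes back at 25; it builds the Z alkene by cross-coupling. Aldehyde 22 with CBr4 and PPh3 (CH2Cl2, 0 °C) would give the dibromoalkene methyl (4S,5E)-4-acetoxy-7-[(1R,5R)-5-(3,3-dibromoprop-2-en-1-yl)-2-oxo-5-{(1S)-1-[2,4,6-tri(propan-2-yl)phenyl]ethoxy}cyclopent-3-en-1-yl]hept-5-enoate F7. Hydrogenolysis with Bu3SnH and Pd(PPh3)4 removes the bromine trans to the chain and should give the (Z)-bromoalkene methyl (4S,5E)-4-acetoxy-7-[(1R,5R)-5-[(2Z)-3-bromoprop-2-en-1-yl]-2-oxo-5-{(1S)-1-[2,4,6-tri(propan-2-yl)phenyl]ethoxy}cyclopent-3-en-1-yl]hept-5-enoate F8. Negishi coupling of F8 with pentylzinc bromide (Pd(PPh3)4, THF, rt) proceeds with retention of alkene geometry and would give 25 under neutral conditions.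

Further compounds
F1 | step 4 | (3S)-2,2-dichloro-3-(2,2-dimethoxyethyl)-3-{(1S)-1-[2,4,6-tri(propan-2-yl)phenyl]ethoxy}cyclobutan-1-one | COC(OC)C[C@]1(O[C@@H](C)c2c(C(C)C)cc(C(C)C)cc2C(C)C)CC(=O)C1(Cl)Cl
F2 | step 5 | 2-chloropent-4-enoic acid (racemic) | OC(=O)C(Cl)CC=C
F3 | step 5 | 2-chloropent-4-enoyl chloride (racemic) | ClC(=O)C(Cl)CC=C
F4 | step 5 | allyl(chloro)ketene (2-chloropenta-1,4-dien-1-one) | C=CCC(Cl)=C=O
F5 | step 5 | (3R)-2-chloro-3-(2,2-dimethoxyethyl)-2-(prop-2-en-1-yl)-3-{(1S)-1-[2,4,6-tri(propan-2-yl)phenyl]ethoxy}cyclobutan-1-one (epimers at the chlorinated carbon) | COC(OC)C[C@@]1(O[C@@H](C)c2c(C(C)C)cc(C(C)C)cc2C(C)C)CC(=O)C1(Cl)CC=C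
F6 | step 5 | (2S,3S)-2-chloro-3-(2,2-dimethoxyethyl)-2-(prop-2-en-1-yl)-3-{(1S)-1-[2,4,6-tri(propan-2-yl)phenyl]ethoxy}cyclopentan-1-one | COC(OC)C[C@@]1(O[C@@H](C)c2c(C(C)C)cc(C(C)C)cc2C(C)C)CCC(=O)[C@@]1(CC=C)Cl
F7 | step 12 | methyl (4S,5E)-4-acetoxy-7-[(1R,5R)-5-(3,3-dibromoprop-2-en-1-yl)-2-oxo-5-{(1S)-1-[2,4,6-tri(propan-2-yl)phenyl]ethoxy}cyclopent-3-en-1-yl]hept-5-enoate | BrC(Br)=CC[C@@]1(O[C@@H](C)c2c(C(C)C)cc(C(C)C)cc2C(C)C)C=CC(=O)[C@@H]1C/C=C/[C@H](CCC(=O)OC)OC(C)=O
F8 | step 12 | methyl (4S,5E)-4-acetoxy-7-[(1R,5R)-5-[(2Z)-3-bromoprop-2-en-1-yl]-2-oxo-5-{(1S)-1-[2,4,6-tri(propan-2-yl)phenyl]ethoxy}cyclopent-3-en-1-yl]hept-5-enoate | Br/C=C\C[C@@]1(O[C@@H](C)c2c(C(C)C)cc(C(C)C)cc2C(C)C)C=CC(=O)[C@@H]1C/C=C/[C@H](CCC(=O)OC)OC(C)=O
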